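## Retrosynthetic overview

1. Numbering as in 1H-isochromene: ring A = carbocycle C4a–C5–C6–C7–C8–C8a, ring B = pyran (O2, C1, C3, C4, C4a, C8a), ring C = arene of the benzoate. The target comes from one acidolysis (tert-butyl ester, two MOM ethers) of the fully assembled bicycle.
2. Ring A is closed last, at C7–C8, by a carbene-catalysed intramolecular crossed benzoin reaction: the C8 aldehyde carbon is polarity-reversed and joined to the C7 ketone carbon. Enabling feature: the α-ketol C8(=O)–C7(OH)(CH3) of ring A, whose C8 sits on the sp2 carbon C8a of ring B and is held cis to the C5–C6–C7 chain by the C8a=C4a double bond.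
3. The benzoin precursor is a monocyclic 2H-pyran with CHO on C8a and an (R)-2-aroyloxy-3-oxobutyl chain on C4a. The C6 ester is made on the open chain; C4a–C5 comes from Suzuki coupling of a 1,2-bis(boronate), with C6 set by Pt-catalysed enantioselective diboration of 2-methyl-2-vinyl-1,3-dioxolane.
4. Ring B is made first: dihydropyranone from 1,1-dimethoxyacetone and 3-chloropropanoyl chloride, Wittig reaction for the acrylate, Vilsmeier chloroformylation to place Cl on C4a and CHO on C8a.
5. Ring order: ring C (bought, as 2,3,4-trimethoxy-6-methylbenzaldehyde) → ring B (step 1) → ring A (step 13).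

Key step: step 13

Assumption: for the chiral phosphonite of step 5 and the triazolium salt of step 13, the enantiomer that leads to (R) at C6 and (R) at C7 is used; both antipodes of each are accessible.

## Route

Step 1
Reactants: 1 1,1-dimethoxypropan-2-one; 2 3-chloropropanoyl chloride
Product: 4 6-(dimethoxymethyl)-2,3-dihydro-4H-pyran-4-one, via chloro diketone 3 (not isolated)
Conditions: MgBr2·OEt2, i-Pr2NEt (excess), CH2Cl2, 0 °C to reflux
Reagents that add atoms: none
Why: Soft-enolisation Claisen-type C-acylation at the methyl group (the only position that enolises readily) should give the 1,3-diketone, whose enol oxygen remote from the chloroethyl arm closes ring B by intramolecular O-alkylation (or elimination and 6-endo oxa-Michael addition), a standard dihydropyranone synthesis.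

Step 2
Reactants: 4 6-(dimethoxymethyl)-2,3-dihydro-4H-pyran-4-one
Product: 5 4-oxo-5,6-dihydro-4H-pyran-2-carbaldehyde
Conditions: aq. HCl (2 M), THF, rt
Reagents that add atoms: water (O)
Why: Acid-catalysed acetal hydrolysis unmasks the aldehyde, and the vinylogous ester ring, which is itself formed and stable under acid, should be kept.

Step 3
Reactants: 5 4-oxo-5,6-dihydro-4H-pyran-2-carbaldehyde; 6 tert-butyl (triphenylphosphoranylidene)acetate
Product: 7 tert-butyl (E)-3-(4-oxo-5,6-dihydro-4H-pyran-2-yl)prop-2-enoate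
Conditions: CH2Cl2, 0 °C to rt
Reagents that add atoms: none
Why: Wittig olefination with a stabilised ylide should react only at the aldehyde (not at the vinylogous ester carbonyl) and give the E-acrylate.

Step 4
Reactants: 7 tert-butyl (E)-3-(4-oxo-5,6-dihydro-4H-pyran-2-yl)prop-2-enoate
Product: 8 tert-butyl (E)-3-(4-chloro-5-formyl-6H-pyran-2-yl)prop-2-enoate
Conditions: POCl3, DMF, CH2Cl2, 0 °C to rt; aq. NaOAc
Reagents that add atoms: N,N-dimethylformamide (CN(C)C=O); phosphoryl chloride (O=P(Cl)(Cl)Cl); water (O)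
Why: Vilsmeier–Haack–Arnold chloroformylation, as in the conversion of chroman-4-ones into 4-chloro-2H-chromene-3-carbaldehydes, should formylate the enol carbon C8a and exchange the ketone oxygen on C4a for chloride, while C4 is deactivated by the acrylate.

Step 5
Reactants: 9 2-methyl-2-vinyl-1,3-dioxolane
Product: 10 2-[(1R)-1,2-bis(4,4,5,5-tetramethyl-1,3,2-dioxaborolan-2-yl)ethyl]-2-methyl-1,3-dioxolane
Conditions: Pt(dba)3 (1 mol%), TADDOL-derived phenylphosphonite with 3,5-diisopropylphenyl groups (1.2 mol%), THF, 60 °C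
Reagents that add atoms: bis(pinacolato)diboron (CC1(C)OB(OC1(C)C)B1OC(C)(C)C(C)(C)O1)
Why: Platinum-catalysed enantioselective 1,2-diboration of a terminal alkene, in which syn addition of the B–B bond to the alkene face selected by the chiral phosphonite sets the future C6 as (R).

Step 6
Reactants: 8 tert-butyl (E)-3-(4-chloro-5-formyl-6H-pyran-2-yl)prop-2-enoate; 10 2-[(1R)-1,2-bis(4,4,5,5-tetramethyl-1,3,2-dioxaborolan-2-yl)ethyl]-2-methyl-1,3-dioxolane
Product: 12 tert-butyl (E)-3-{5-formyl-4-[(2R)-2-hydroxy-2-(2-methyl-1,3-dioxolan-2-yl)ethyl]-6H-pyran-2-yl}prop-2-enoate, via secondary boronate 11 (not isolated)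
Conditions: Pd(OAc)2 (2 mol%), RuPhos (2.4 mol%), K3PO4, THF/H2O (10:1), 60 °C; then NaBO3·4H2O, THF/H2O, rt
Reagents that add atoms: sodium perborate tetrahydrate ([Na+].[O-]OB=O.O.O.O.O)
Why: Suzuki–Miyaura coupling of a vicinal bis(boronate), in which the neighbouring boronate activates only the primary C–B bond for transfer to the vinylpalladium formed from the activated β-chloro enal, followed by stereoretentive oxidation of the remaining secondary C–B bond to the C6 hydroxyl.

Step 7
Reactants: 13 2,3,4-trimethoxy-6-methylbenzaldehyde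
Product: 14 2,3,4-trihydroxy-6-methylbenzaldehyde
Conditions: BBr3, CH2Cl2, −78 °C to rt; H2O
Reagents that add atoms: none
Why: Lewis acid-mediated O-demethylation with BBr3 should cleave all three aryl methyl ethers, and the aldehyde is recovered on aqueous work-up.

Step 8
Reactants: 14 2,3,4-trihydroxy-6-methylbenzaldehyde
Product: 15 2-hydroxy-3,4-bis(methoxymethoxy)-6-methylbenzaldehyde
Conditions: MOMCl (2.1 equiv), i-Pr2NEt, CH2Cl2, 0 °C
Reagents that add atoms: chloromethyl methyl ether (COCCl)
Why: Williamson-type alkoxymethylation should spare the 2-hydroxyl, which is hydrogen-bonded to the formyl group and least nucleophilic, as in the known selective 3,4-dialkylation of 2,3,4-trihydroxybenzaldehyde.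

Step 9
Reactants: 15 2-hydroxy-3,4-bis(methoxymethoxy)-6-methylbenzaldehyde
Product: 16 2-methoxy-3,4-bis(methoxymethoxy)-6-methylbenzaldehyde
Conditions: MeI, K2CO3, DMF, 40 °C
Reagents that add atoms: iodomethane (CI)
Why: Williamson O-methylation of the remaining chelated phenol under carbonate base, conditions that leave the MOM acetals untouched.

Step 10
Reactants: 16 2-methoxy-3,4-bis(methoxymethoxy)-6-methylbenzaldehyde
Product: 17 2-methoxy-3,4-bis(methoxymethoxy)-6-methylbenzoic acid
Conditions: NaClO2, NaH2PO4, 2-methylbut-2-ene, t-BuOH/H2O, rt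
Reagents that add atoms: sodium chlorite ([Na+].[O-]Cl=O)
Why: Pinnick oxidation converts the hindered aryl aldehyde into the acid at buffered pH, where the MOM ethers and the electron-rich ring (protected by the hypochlorite scavenger) should survive.

Step 11
Reactants: 17 2-methoxy-3,4-bis(methoxymethoxy)-6-methylbenzoic acid; 12 tert-butyl (E)-3-{5-formyl-4-[(2R)-2-hydroxy-2-(2-methyl-1,3-dioxolan-2-yl)ethyl]-6H-pyran-2-yl}prop-2-enoate
Product: 19 (1R)-2-{2-[(E)-3-tert-butoxy-3-oxoprop-1-enyl]-5-formyl-6H-pyran-4-yl}-1-(2-methyl-1,3-dioxolan-2-yl)ethyl 2-methoxy-3,4-bis(methoxymethoxy)-6-methylbenzoate, via acid chloride 18 (not isolated)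
Conditions: 1-chloro-N,N,2-trimethylprop-1-en-1-amine, CH2Cl2, 0 °C to rt; then alcohol 12, Et3N, DMAP, CH2Cl2, rt to 40 °C
Reagents that add atoms: none
Why: The acid is turned into its chloride under neutral conditions with the Ghosez reagent (no HCl, so the MOM ethers survive) and DMAP-catalysed acylation esterifies the C6 hydroxyl without touching the C6–O bond, so (R) is kept.

Step 12
Reactants: 19 (1R)-2-{2-[(E)-3-tert-butoxy-3-oxoprop-1-enyl]-5-formyl-6H-pyran-4-yl}-1-(2-methyl-1,3-dioxolan-2-yl)ethyl 2-methoxy-3,4-bis(methoxymethoxy)-6-methylbenzoate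
Product: 20 (2R)-1-{2-[(E)-3-tert-butoxy-3-oxoprop-1-enyl]-5-formyl-6H-pyran-4-yl}-3-oxobutan-2-yl 2-methoxy-3,4-bis(methoxymethoxy)-6-methylbenzoate
Conditions: Ce(OTf)3 (cat.), wet MeNO2, rt
Reagents that add atoms: water (O)
Why: Lewis acid-catalysed hydrolysis of the dioxolane unmasks the C7 methyl ketone under near-neutral conditions that aryl MOM ethers, the tert-butyl ester and the vinylogous ester ring should tolerate, and because C6–O is already acylated no acyloin shift can scramble C6.

Step 13
Reactants: 20 (2R)-1-{2-[(E)-3-tert-butoxy-3-oxoprop-1-enyl]-5-formyl-6H-pyran-4-yl}-3-oxobutan-2-yl 2-methoxy-3,4-bis(methoxymethoxy)-6-methylbenzoate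
Product: 21 (6R,7R)-3-[(E)-3-tert-butoxy-3-oxoprop-1-enyl]-7-hydroxy-7-methyl-8-oxo-5,6,7,8-tetrahydro-1H-isochromen-6-yl 2-methoxy-3,4-bis(methoxymethoxy)-6-methylbenzoate
Conditions: 2-mesityl-5a,10b-dihydro-4H,6H-indeno[2,1-b][1,2,4]triazolo[4,3-d][1,4]oxazin-2-ium chloride (10 mol%, matched enantiomer), i-Pr2NEt (10 mol%), toluene, rt, argon
Reagents that add atoms: none
Why: The carbene adds to the C8 aldehyde and proton transfer gives the Breslow intermediate, an acyl anion equivalent at C8, which attacks the C7 ketone carbonyl; proton transfer and loss of the carbene release the α-ketol. The closest known reaction is the carbene-catalysed intramolecular crossed aldehyde–ketone benzoin reaction that gives 2-hydroxy-2-alkyltetralones and 3-hydroxychromanones with a quaternary carbinol. Ring A closes in a 6-exo-trig mode (C8 onto the C7 carbonyl, its oxygen outside the new ring), with the C8a=C4a double bond of ring B holding the aldehyde and the side chain cis. The new stereocentre C7 (R, hydroxyl cis to the C6 ester oxygen) is set by the aminoindanol backbone of the catalyst, in a half-chair transition state with the C6 aroyloxy group and the C7 methyl group pseudo-equatorial; whether the C6 centre reinforces or opposes this is not settled, which is why the catalyst enantiomer is chosen for the matched case. The step needs acyl anion reactivity at C8 (not homoenolate, Stetter or self-condensation pathways), no β-elimination of the C6 carboxylate, and face selectivity at the ketone: only the ketone is within reach of C8 through a six-membered transition state, the acrylate lies across ring B, the tetrasubstituted enal is too hindered to dimerise, the α-acyloxy group activates the ketone, and a weak amine base in catalytic amount should not deprotonate C5 or C6. The di-ortho-substituted benzoate is too hindered to migrate to the new tertiary alkoxide.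

Step 14
Reactants: 21 (6R,7R)-3-[(E)-3-tert-butoxy-3-oxoprop-1-enyl]-7-hydroxy-7-methyl-8-oxo-5,6,7,8-tetrahydro-1H-isochromen-6-yl 2-methoxy-3,4-bis(methoxymethoxy)-6-methylbenzoate
Product: 22 (E)-3-[(6R,7R)-6-(3,4-dihydroxy-2-methoxy-6-methylbenzoyl)oxy-7-hydroxy-7-methyl-8-oxo-5,6,7,8-tetrahydro-1H-isochromen-3-yl]prop-2-enoic acid
Conditions: TFA/CH2Cl2/H2O (30:65:5), 0 °C to rt
Reagents that add atoms: none
Why: Acidolysis cleaves the tert-butyl ester (loss of isobutene) and both phenolic MOM acetals in one operation, while the hindered benzoate, the tertiary α-ketol and the vinylogous ester chromophore are expected to withstand brief exposure to acid.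

## Compound list

1 | 1,1-dimethoxypropan-2-one | COC(OC)C(C)=O | starting material
2 | 3-chloropropanoyl chloride | ClCCC(=O)Cl | starting material
3 | 6-chloro-1,1-dimethoxyhexane-2,4-dione (chloro diketone, not isolated) | COC(OC)C(=O)CC(=O)CCCl | intermediate
4 | 6-(dimethoxymethyl)-2,3-dihydro-4H-pyran-4-one | COC(OC)C1=CC(=O)CCO1 | intermediate
5 | 4-oxo-5,6-dihydro-4H-pyran-2-carbaldehyde | O=CC1=CC(=O)CCO1 | intermediate
6 | tert-butyl (triphenylphosphoranylidene)acetate | CC(C)(C)OC(=O)C=P(c1ccccc1)(c1ccccc1)c1ccccc1 | starting material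
7 | tert-butyl (E)-3-(4-oxo-5,6-dihydro-4H-pyran-2-yl)prop-2-enoate | CC(C)(C)OC(=O)/C=C/C1=CC(=O)CCO1 | intermediate
8 | tert-butyl (E)-3-(4-chloro-5-formyl-6H-pyran-2-yl)prop-2-enoate | CC(C)(C)OC(=O)/C=C/C1=CC(Cl)=C(C=O)CO1 | intermediate
9 | 2-methyl-2-vinyl-1,3-dioxolane | C=CC1(C)OCCO1 | starting material
10 | 2-[(1R)-1,2-bis(4,4,5,5-tetramethyl-1,3,2-dioxaborolan-2-yl)ethyl]-2-methyl-1,3-dioxolane | CC1(C)OB(OC1(C)C)[C@@H](C2(C)OCCO2)CB3OC(C)(C)C(C)(C)O3 | intermediate
11 | tert-butyl (E)-3-{5-formyl-4-[(2R)-2-(2-methyl-1,3-dioxolan-2-yl)-2-(4,4,5,5-tetramethyl-1,3,2-dioxaborolan-2-yl)ethyl]-6H-pyran-2-yl}prop-2-enoate (secondary boronate, not isolated) | CC1(C)OB(OC1(C)C)[C@@H](C2(C)OCCO2)CC3=C(C=O)COC(/C=C/C(=O)OC(C)(C)C)=C3 | intermediate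
12 | tert-butyl (E)-3-{5-formyl-4-[(2R)-2-hydroxy-2-(2-methyl-1,3-dioxolan-2-yl)ethyl]-6H-pyran-2-yl}prop-2-enoate | O[C@@H](C1(C)OCCO1)CC2=C(C=O)COC(/C=C/C(=O)OC(C)(C)C)=C2 | intermediate
13 | 2,3,4-trimethoxy-6-methylbenzaldehyde | COc1cc(C)c(C=O)c(OC)c1OC | starting material
14 | 2,3,4-trihydroxy-6-methylbenzaldehyde | Oc1cc(C)c(C=O)c(O)c1O | intermediate
15 | 2-hydroxy-3,4-bis(methoxymethoxy)-6-methylbenzaldehyde | COCOc1cc(C)c(C=O)c(O)c1OCOC | intermediate
16 | 2-methoxy-3,4-bis(methoxymethoxy)-6-methylbenzaldehyde | COCOc1cc(C)c(C=O)c(OC)c1OCOC | intermediate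
17 | 2-methoxy-3,4-bis(methoxymethoxy)-6-methylbenzoic acid | COCOc1cc(C)c(C(=O)O)c(OC)c1OCOC | intermediate
18 | 2-methoxy-3,4-bis(methoxymethoxy)-6-methylbenzoyl chloride (acid chloride, not isolated) | COCOc1cc(C)c(C(=O)Cl)c(OC)c1OCOC | intermediate
19 | (1R)-2-{2-[(E)-3-tert-butoxy-3-oxoprop-1-enyl]-5-formyl-6H-pyran-4-yl}-1-(2-methyl-1,3-dioxolan-2-yl)ethyl 2-methoxy-3,4-bis(methoxymethoxy)-6-methylbenzoate | COCOc1cc(C)c(C(=O)O[C@@H](C2(C)OCCO2)CC3=C(C=O)COC(/C=C/C(=O)OC(C)(C)C)=C3)c(OC)c1OCOC | intermediate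
20 | (2R)-1-{2-[(E)-3-tert-butoxy-3-oxoprop-1-enyl]-5-formyl-6H-pyran-4-yl}-3-oxobutan-2-yl 2-methoxy-3,4-bis(methoxymethoxy)-6-methylbenzoate | COCOc1cc(C)c(C(=O)O[C@@H](C(C)=O)CC2=C(C=O)COC(/C=C/C(=O)OC(C)(C)C)=C2)c(OC)c1OCOC | intermediate
21 | (6R,7R)-3-[(E)-3-tert-butoxy-3-oxoprop-1-enyl]-7-hydroxy-7-methyl-8-oxo-5,6,7,8-tetrahydro-1H-isochromen-6-yl 2-methoxy-3,4-bis(methoxymethoxy)-6-methylbenzoate | COCOc1cc(C)c(C(=O)O[C@@H]2CC3=C(COC(/C=C/C(=O)OC(C)(C)C)=C3)C(=O)[C@]2(C)O)c(OC)c1OCOC | intermediate
22 | (E)-3-[(6R,7R)-6-(3,4-dihydroxy-2-methoxy-6-methylbenzoyl)oxy-7-hydroxy-7-methyl-8-oxo-5,6,7,8-tetrahydro-1H-isochromen-3-yl]prop-2-enoic acid | COc1c(O)c(O)cc(C)c1C(=O)O[C@@H]1CC2=C(COC(/C=C/C(=O)O)=C2)C(=O)[C@]1(C)O | target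

## Step count

Total steps: 14. Longest linear sequence: 9 steps (steps 1, 2, 3, 4, 6, 11, 12, 13, 14).

## Steps most likely to fail

**Step 13 (key step).** The carbene may fail to turn the electron-rich, vinylogous formate-type aldehyde into the acyl anion equivalent. Base may remove a C5 proton so that the C6 carboxylate is lost by β-elimination. The catalyst and the C6 substituent may oppose each other, so that face selectivity at the ketone erodes.

**Step 6.** Aqueous base may hydrolyse the vinylogous acid chloride 8 before oxidative addition. The alkylboron partner may undergo protodeboronation, or the alkylpalladium intermediate β-hydride elimination. The vinylpalladium may also react in a Heck mode with the acrylate of a second molecule.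

The fallback sets out from 8 and comes back at 20. A Heck reaction of 8 with but-3-en-2-ol (Pd(OAc)2, Bu4NCl, NaHCO3, DMF, 50 °C) gives, after β-hydride elimination toward the carbinol and tautomerisation, the 3-oxobutyl compound F1. L-Proline-catalysed α-aminoxylation with nitrosobenzene at the methylene side of the methyl ketone (enamine catalysis, same facial sense as the known (R)-product from cyclohexanone) gives the (R)-anilinooxy ketone F2. N–O cleavage (Zn, AcOH, THF, 0 °C) gives the (R)-hydroxy ketone F3, and acylation with acid chloride 18 (made from 17 as in step 11) gives 20, so steps 11 and 12 are skipped.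

**Step 4.** Formylation may occur at C4 instead of C8a. The acidic Vilsmeier medium may cleave the tert-butyl ester. The monocyclic 2H-pyran may open by valence isomerisation and polymerise during work-up.

The fallback sets out from 7 and comes back at 12. It brings in the formyl carbon masked and keeps the ketone oxygen as the leaving group. Ketone 7 is converted (TMSOTf, Et3N, CH2Cl2, 0 °C) into the silyl dienol ether F4. A Mukaiyama-type reaction with trimethyl orthoformate (BF3·OEt2, −78 °C) gives the β-keto acetal F5. KHMDS and PhNTf2 give the enol triflate F6, since only C8a can enolise. Wet silica gel with oxalic acid unmasks the aldehyde to give the formyl triflate F7, which takes the place of 8 in step 6 and gives 12.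

## Further compounds

F1 | step 6 | tert-butyl (E)-3-[5-formyl-4-(3-oxobutyl)-6H-pyran-2-yl]prop-2-enoate | CC(=O)CCC1=C(C=O)COC(/C=C/C(=O)OC(C)(C)C)=C1
F2 | step 6 | tert-butyl (E)-3-{4-[(2R)-2-(anilinooxy)-3-oxobutyl]-5-formyl-6H-pyran-2-yl}prop-2-enoate | CC(=O)[C@H](ONc1ccccc1)CC1=C(C=O)COC(/C=C/C(=O)OC(C)(C)C)=C1
F3 | step 6 | tert-butyl (E)-3-{5-formyl-4-[(2R)-2-hydroxy-3-oxobutyl]-6H-pyran-2-yl}prop-2-enoate | CC(=O)[C@H](O)CC1=C(C=O)COC(/C=C/C(=O)OC(C)(C)C)=C1
F4 | step 4 | tert-butyl (E)-3-[4-(trimethylsilyloxy)-6H-pyran-2-yl]prop-2-enoate | C[Si](C)(C)OC1=CCOC(/C=C/C(=O)OC(C)(C)C)=C1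
F5 | step 4 | tert-butyl (E)-3-[5-(dimethoxymethyl)-4-oxo-5,6-dihydro-4H-pyran-2-yl]prop-2-enoate | COC(OC)C1COC(/C=C/C(=O)OC(C)(C)C)=CC1=O
F6 | step 4 | tert-butyl (E)-3-[5-(dimethoxymethyl)-4-(trifluoromethylsulfonyloxy)-6H-pyran-2-yl]prop-2-enoate | COC(OC)C1=C(OS(=O)(=O)C(F)(F)F)C=C(/C=C/C(=O)OC(C)(C)C)OC1
F7 | step 4 | tert-butyl (E)-3-[5-formyl-4-(trifluoromethylsulfonyloxy)-6H-pyran-2-yl]prop-2-enoate | O=CC1=C(OS(=O)(=O)C(F)(F)F)C=C(/C=C/C(=O)OC(C)(C)C)OC1
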